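The runs come from a simulation with constants of no real substance, and the scatter is random.

Slowness comes first: by 5.00 h the north-east flask had received reagent for 18.0% of its substrate, yet it shows 4.6% target, so target lags the feed.

| setting | north-east | teal | blue |
|---|---|---|---|
| substrate | 0.10 M | 0.10 M | 0.10 M |
| reagent | 0.90 equiv (fed, over 25 h) | 0.900 equiv (fed, over 25 h) | 0.900 equiv (fed, over 25 h) |
| free catalyst | 3.2 mol% | 2.1 mol% | 2.1 mol% |
| temperature | −10 °C |  |  |
| remark | run made earlier | at −10 °C until 12 h, from then on at 40 °C | at −10 °C throughout |
| time |  | 25 h | 25 h |

north-east run (percent of the substrate charged)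

| time / h | target / % | over-reaction product / % |
|---|---|---|
| 1.00 | 0 | 0.3 |
| 2.00 | 0.7 | 0 |
| 3.00 | 2.8 | 0 |
| 4.00 | 3.2 | 0.4 |
| 5.00 | 4.6 | 0.6 |

(standard deviation of a reading: 0.5 percentage points)

- a species is counted by the substrate in it: one homo dimer counts as two
- amounts and yields of target count crystals too
- given per volume of solution although it is solid: crystals
- steps under discussion: crystals <-> target; catalyst intermediate C -> free catalyst + target; substrate + free catalyst <-> catalyst intermediate A; target -> over-reaction product; 2 substrate -> homo dimer; catalyst intermediate A <-> catalyst intermediate B; reagent + catalyst intermediate B -> catalyst intermediate C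
- the earlier runs do not show what temperature does; that part of a forecast is a guess
- no earlier run changes the charge of free catalyst; that part of a forecast is a guess

- the flask that ends with the higher share of target in all that became target or over-reaction product, or "neither" when 2 percentage points or less lies between them (teal / blue / neither)
- share of target in all that became target or over-reaction product, teal
- share of target in all that became target or over-reaction product, blue

*What sets the share?* If target is made steadily and lost first order, its portions have ages spread evenly from zero to the end of the run. The share is then their average survival. With exposure E, the loss constant times the hours, that average is (1 − e^−E)/E, and concentration does not enter it.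

*Where do you get the loss constant?* I replace the target curve by its mean, 2.26%. Dividing the over-reaction product at 5.00 h by that mean times the hours reads 0.0531 h⁻¹. For blue, E is 1.33, and the mean survival is 55.4%.

*Isn't a single mean age crude?* Taking every portion at the mean residence time, half the run, gives 51.5%, an error of 3.9 percentage points.

*And the weak spot?* The scatter is the weak spot. One standard deviation more on that reading gives E = 2.43 and a share of 37.5%, a larger shift than the error of the mean age.

*Your commitment?* For blue, I say 55.4%. For teal I can only guess what warming does, but a larger E lowers the share, so I put teal below blue.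

The forecast also chose blue, with teal at 35% (10% to 70%) and blue at 85% (68% to 97%). It reasoned that “Crystals probably cap dissolved target and protect it”, and its blue figure stands above my 55.4%.

The simulation gives blue as the higher: teal 0.0882%, blue 35.5%.

    crystals ⇌ target, rate k1*(cs1 - [target]) while solid is left; crystals form when [target] > cs1 (solubility = 0.0630 M, k = 0.410 h⁻¹)
    catalyst intermediate C → free catalyst + target (k = 7.20 h⁻¹, Ea = 68.0 kJ mol⁻¹)
    substrate + free catalyst ⇌ catalyst intermediate A (K = 43.0 M⁻¹, k = 35.0 M⁻¹ h⁻¹, Ea = 47.0 kJ mol⁻¹, ΔH = −25.0 kJ mol⁻¹)
    target → over-reaction product (k = 0.120 h⁻¹, Ea = 77.0 kJ mol⁻¹)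
    2 substrate → homo dimer (k = 7.10 × 10⁻⁴ M⁻¹ h⁻¹, Ea = 81.0 kJ mol⁻¹)
    catalyst intermediate A ⇌ catalyst intermediate B (K = 6.80, k = 2.30 h⁻¹, Ea = 79.0 kJ mol⁻¹, ΔH = −43.0 kJ mol⁻¹)
    reagent + catalyst intermediate B → catalyst intermediate C (k = 100 M⁻¹ h⁻¹, Ea = 56.0 kJ mol⁻¹)
    (constants at −10 °C)

Blue's share lies below my 55.4%, with crystals at 0% at 25.0 h. The half-life of dissolved target by over-reaction alone, 5.8 h in teal at its first temperature, is short against the 25 h run; blue stays at that temperature, and the half-life gives E = 3.00 and a mean survival of 31.7%.

Mean survival contains no concentration, so the teal recipe at 0.060 M of substrate should repeat teal's 0.0882%. That flask computes to 0.100%.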